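Ring B of the 1,2-dihydronaphthalene is cut at C1–C1', C2–C3 and C3=C4. The cut exploits that C1 is the β carbon and C2 the α carbon of the C2 aroyl ketone, while C3 is the α carbon of the second aroyl ketone and C4 is a ring A benzylic carbon at the aldehyde oxidation level. One operation therefore joins a ring A chalcone, an aryl nucleophile and a phenacyl bromide by asymmetric conjugate arylation, enolate alkylation and aldol condensation, setting C1 and C2 and closing ring B. The precursor is the ring A chalcone whose C4 aldehyde is masked as a dimethyl acetal, with all phenols as isopropyl ethers.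

Key step: step 9

Remark on the chemistry: atoms are labelled as in the 1,2-dihydronaphthalene core (C1 to C4, C4a, C5 to C8, C8a; C1' is the aryl carbon on C1); the target SMILES corresponds to (1R,2R), with the C1 aryl and the C2 aroyl group cis.

Assumption: (S)-binap is taken to deliver the aryl group to the si face of C1 of the (E)-enone, as the usual face-selection model for this ligand predicts; the sense is to be confirmed on compound 17, and (R)-binap would be used if it proved opposite.

Step 1
Reactants: 1 5-hydroxyvanillin (3,4-dihydroxy-5-methoxybenzaldehyde)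
Product: 2 3,4-diisopropoxy-5-methoxybenzaldehyde
Conditions: 2-bromopropane (3 equiv), K2CO3 (3 equiv), DMF, 70 °C, N2
Reagents that add atoms: 2-bromopropane, CC(C)Br
Why: Williamson ether synthesis on both phenoxides should proceed cleanly, since the aldehyde is inert to carbonate and exclusion of air prevents oxidation of the catechol.

Step 2
Reactants: 2 3,4-diisopropoxy-5-methoxybenzaldehyde
Product: 3 5-(dimethoxymethyl)-1,2-diisopropoxy-3-methoxybenzene
Conditions: HC(OMe)3 (3 equiv), p-TsOH·H2O (2 mol%), MeOH, rt; Et3N quench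
Reagents that add atoms: trimethyl orthoformate, COC(OC)OC; methanol, CO
Why: Acid-catalysed acetalisation, driven to completion by the orthoformate as water scavenger, masks the future C4 aldehyde and supplies a directing group for the next step.

Step 3
Reactants: 3 5-(dimethoxymethyl)-1,2-diisopropoxy-3-methoxybenzene
Product: 5 2-(dimethoxymethyl)-4,5-diisopropoxy-6-methoxybenzaldehyde, via aryllithium 4 (not isolated)
Conditions: n-BuLi (1.2 equiv), Et2O, 0 °C → rt; DMF (2 equiv), −78 °C → rt; H2O
Reagents that add atoms: N,N-dimethylformamide, CN(C)C=O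
Why: Directed ortho-metalation followed by formylation with DMF should take place at C8a, whose C–H bond lies between two coordinating groups (acetal and methoxy), because at the other ortho site the isopropyl group, turned toward C5–H by the neighbouring isopropoxy group, hinders the base.

Step 4
Reactants: 6 4-hydroxyacetophenone
Product: 7 4-isopropoxyacetophenone
Conditions: 2-bromopropane (1.5 equiv), K2CO3 (2 equiv), DMF, 70 °C
Reagents that add atoms: 2-bromopropane, CC(C)Br
Why: Williamson ether synthesis of a phenoxide with a secondary bromide in a dipolar aprotic solvent is routine and leaves the methyl ketone untouched.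

Step 5
Reactants: 5 2-(dimethoxymethyl)-4,5-diisopropoxy-6-methoxybenzaldehyde; 7 4-isopropoxyacetophenone
Product: 8 (E)-3-[2-(dimethoxymethyl)-4,5-diisopropoxy-6-methoxyphenyl]-1-(4-isopropoxyphenyl)prop-2-en-1-one
Conditions: KOH (2 equiv), EtOH, 20–40 °C
Reagents that add atoms: none
Why: Claisen–Schmidt condensation, in which the enolate of 7 adds to the non-enolisable aldehyde 5 and E1cB dehydration gives the thermodynamically favoured (E)-enone, while the acetal is inert to base.

Step 6
Reactants: 9 3-methoxycatechol (3-methoxybenzene-1,2-diol)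
Product: 10 1,2-diisopropoxy-3-methoxybenzene
Conditions: 2-bromopropane (3 equiv), K2CO3 (3 equiv), DMF, 70 °C, N2
Reagents that add atoms: 2-bromopropane, CC(C)Br
Why: Williamson ether synthesis on both catechol oxygens, run under nitrogen to avoid quinone formation.

Step 7
Reactants: 10 1,2-diisopropoxy-3-methoxybenzene
Product: 12 (3,4-diisopropoxy-2-methoxyphenyl)titanium triisopropoxide, via aryllithium 11 (not isolated)
Conditions: n-BuLi (0.95 equiv), THF, 0 °C → rt; ClTi(OiPr)3 (0.95 equiv), −78 °C → rt; used as titrated THF solution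
Reagents that add atoms: chlorotitanium triisopropoxide, CC(C)O[Ti](Cl)(OC(C)C)OC(C)C
Why: Directed ortho-metalation next to the methoxy group (the flanked, bulky isopropoxy groups being poor directing groups) and lithium-to-titanium transmetalation should give the aryltitanium reagent, the slight deficit of n-BuLi ensuring that no butyltitanium species reaches the key step.

Step 8
Reactants: 7 4-isopropoxyacetophenone
Product: 13 2-bromo-1-(4-isopropoxyphenyl)ethanone
Conditions: CuBr2 (2.1 equiv), EtOAc/CHCl3 (1:1), reflux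
Reagents that add atoms: copper dibromide, Br[Cu]Br
Why: α-Bromination of an aryl methyl ketone through its enol with CuBr2 is selective for the α position and should leave the electron-rich ring unbrominated.

Step 9
Reactants: 8 (E)-3-[2-(dimethoxymethyl)-4,5-diisopropoxy-6-methoxyphenyl]-1-(4-isopropoxyphenyl)prop-2-en-1-one; 12 (3,4-diisopropoxy-2-methoxyphenyl)titanium triisopropoxide; 13 2-bromo-1-(4-isopropoxyphenyl)ethanone
Product: 17 [(1R,2R)-1-(3,4-diisopropoxy-2-methoxyphenyl)-6,7-diisopropoxy-8-methoxy-1,2-dihydronaphthalene-2,3-diyl]bis[(4-isopropoxyphenyl)methanone], via titanium enolate 14 (not isolated), via diketone acetal 15 (not isolated), via diketone aldehyde 16 (not isolated)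
Conditions: [Rh(OH)((S)-binap)]2 (1.5 mol%), 12 (1.6 equiv), THF, 20–40 °C; LiOiPr (1.6 equiv), then 13 (2.0 equiv), −20 °C → rt; then 1 M aq HCl, THF, 0 °C → rt
Reagents that add atoms: none
Why: Transmetalation from 12 gives an aryl complex of monovalent rhodium that inserts the C1=C2 bond of 8 on the face chosen by (S)-binap, a second transmetalation releases the titanium (Z)-enolate 14, LiOiPr turns it into the more nucleophilic lithium titanate that is C-alkylated at C2 by 13 to give 15, and dilute acid then hydrolyses the acetal to 16, whose C3 methylene enol adds to the C4 aldehyde and loses water. The closest known reaction type is the rhodium/binap-catalysed asymmetric 1,4-addition of aryltitanium triisopropoxides with electrophilic trapping of the titanium enolate, followed by an ordinary acid-catalysed intramolecular aldol condensation. Ring B closes in the 6-(enolexo)-exo-trig mode, and dehydration to the C3=C4 enone makes the closure irreversible. C1 is set by the catalyst, which should deliver the aryl group to the si face of C1 and give 1R; C2 is set by the substrate, because in the enolate conformer that minimises A(1,3) strain the C1–H bond eclipses the enolate double bond and 13 approaches anti to the di-ortho-substituted ring A aryl, which places the C1 aryl and the C2 aroyl group cis. The step needs C-alkylation in preference to attack on the carbonyl group of 13, closure through C3 and not C2, and no epimerisation at C2: the soft titanate and the SN2-reactive bromide favour the first, the fact that an aldol at the fully substituted C2 could not dehydrate and would revert secures the second, and dilute aqueous acid at room temperature serves the third while keeping Paal–Knorr furan formation and Bradsher-type attack of the C1 aryl ring on C4 out of reach.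

Step 10
Reactants: 17 [(1R,2R)-1-(3,4-diisopropoxy-2-methoxyphenyl)-6,7-diisopropoxy-8-methoxy-1,2-dihydronaphthalene-2,3-diyl]bis[(4-isopropoxyphenyl)methanone]
Product: 18 [(1R,2R)-1-(3,4-dihydroxy-2-methoxyphenyl)-6,7-dihydroxy-8-methoxy-1,2-dihydronaphthalene-2,3-diyl]bis[(4-hydroxyphenyl)methanone] (CNP0335881.1)
Conditions: BCl3 (1 M in CH2Cl2, 15 equiv), CH2Cl2, −78 → 0 °C, Ar; MeOH then H2O at −78 °C
Reagents that add atoms: none
Why: Lewis acid-mediated dealkylation, in which BCl3 cleaves the six secondary alkyl aryl ethers by ionisation to 2-chloropropane at low temperature while the methyl ethers, none of which is ortho to a carbonyl group, should persist, and the low temperature with an acidic, oxygen-free work-up should protect the epimerisable C2 centre and the catechols.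

Compound list

1 | 5-hydroxyvanillin (3,4-dihydroxy-5-methoxybenzaldehyde) | COc1cc(C=O)cc(O)c1O | starting material
2 | 3,4-diisopropoxy-5-methoxybenzaldehyde | COc1cc(C=O)cc(OC(C)C)c1OC(C)C | intermediate
3 | 5-(dimethoxymethyl)-1,2-diisopropoxy-3-methoxybenzene | COc1cc(C(OC)OC)cc(OC(C)C)c1OC(C)C | intermediate
4 | [6-(dimethoxymethyl)-3,4-diisopropoxy-2-methoxyphenyl]lithium | COc1c([Li])c(C(OC)OC)cc(OC(C)C)c1OC(C)C | intermediate (not isolated)
5 | 2-(dimethoxymethyl)-4,5-diisopropoxy-6-methoxybenzaldehyde | COc1c(C=O)c(C(OC)OC)cc(OC(C)C)c1OC(C)C | intermediate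
6 | 4-hydroxyacetophenone | CC(=O)c1ccc(O)cc1 | starting material
7 | 4-isopropoxyacetophenone | CC(=O)c1ccc(OC(C)C)cc1 | intermediate
8 | (E)-3-[2-(dimethoxymethyl)-4,5-diisopropoxy-6-methoxyphenyl]-1-(4-isopropoxyphenyl)prop-2-en-1-one (ring A chalcone, C4 as dimethyl acetal) | COC(OC)c1cc(OC(C)C)c(OC(C)C)c(OC)c1/C=C/C(=O)c1ccc(OC(C)C)cc1 | intermediate
9 | 3-methoxycatechol | COc1cccc(O)c1O | starting material
10 | 1,2-diisopropoxy-3-methoxybenzene | COc1cccc(OC(C)C)c1OC(C)C | intermediate
11 | (3,4-diisopropoxy-2-methoxyphenyl)lithium | COc1c([Li])ccc(OC(C)C)c1OC(C)C | intermediate (not isolated)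
12 | (3,4-diisopropoxy-2-methoxyphenyl)titanium triisopropoxide | CC(C)O[Ti](OC(C)C)(OC(C)C)c1ccc(OC(C)C)c(OC(C)C)c1OC | intermediate
13 | 2-bromo-1-(4-isopropoxyphenyl)ethanone | O=C(CBr)c1ccc(OC(C)C)cc1 | intermediate
14 | triisopropoxytitanium (Z)-enolate of (3R)-3-[2-(dimethoxymethyl)-4,5-diisopropoxy-6-methoxyphenyl]-3-(3,4-diisopropoxy-2-methoxyphenyl)-1-(4-isopropoxyphenyl)propan-1-one | COC(OC)c1cc(OC(C)C)c(OC(C)C)c(OC)c1[C@@H](c1ccc(OC(C)C)c(OC(C)C)c1OC)/C=C(\O[Ti](OC(C)C)(OC(C)C)OC(C)C)c1ccc(OC(C)C)cc1 | intermediate (not isolated)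
15 | (2S)-2-[(R)-[2-(dimethoxymethyl)-4,5-diisopropoxy-6-methoxyphenyl](3,4-diisopropoxy-2-methoxyphenyl)methyl]-1,4-bis(4-isopropoxyphenyl)butane-1,4-dione | COC(OC)c1cc(OC(C)C)c(OC(C)C)c(OC)c1[C@@H](c1ccc(OC(C)C)c(OC(C)C)c1OC)[C@H](CC(=O)c1ccc(OC(C)C)cc1)C(=O)c1ccc(OC(C)C)cc1 | intermediate (not isolated)
16 | 2-[(1R,2S)-1-(3,4-diisopropoxy-2-methoxyphenyl)-2-(4-isopropoxybenzoyl)-4-(4-isopropoxyphenyl)-4-oxobutyl]-4,5-diisopropoxy-3-methoxybenzaldehyde | O=Cc1cc(OC(C)C)c(OC(C)C)c(OC)c1[C@@H](c1ccc(OC(C)C)c(OC(C)C)c1OC)[C@H](CC(=O)c1ccc(OC(C)C)cc1)C(=O)c1ccc(OC(C)C)cc1 | intermediate (not isolated)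
17 | [(1R,2R)-1-(3,4-diisopropoxy-2-methoxyphenyl)-6,7-diisopropoxy-8-methoxy-1,2-dihydronaphthalene-2,3-diyl]bis[(4-isopropoxyphenyl)methanone] (cis; hexa-O-isopropyl ether of the target) | COc1c([C@@H]2c3c(cc(OC(C)C)c(OC(C)C)c3OC)C=C(C(=O)c3ccc(OC(C)C)cc3)[C@@H]2C(=O)c2ccc(OC(C)C)cc2)ccc(OC(C)C)c1OC(C)C | intermediate
18 | [(1R,2R)-1-(3,4-dihydroxy-2-methoxyphenyl)-6,7-dihydroxy-8-methoxy-1,2-dihydronaphthalene-2,3-diyl]bis[(4-hydroxyphenyl)methanone] (cis; CNP0335881.1) | COc1c([C@@H]2c3c(cc(O)c(O)c3OC)C=C(C(=O)c3ccc(O)cc3)[C@@H]2C(=O)c2ccc(O)cc2)ccc(O)c1O | target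

Total step count: 10. Longest linear sequence: 6 steps (steps 1, 2, 3, 5, 9, 10).

Steps most likely to fail

Step 9. What may go wrong: insertion of the hindered, di-ortho-substituted enone into the ortho-substituted aryl–rhodium bond may be slow; the titanate enolate may attack the carbonyl group of 13 instead of displacing bromide; or the acid stage may be reached before the alkylation is complete. Fallback (sets out from 11 and 8, returns at 15): the three events are separated into known single operations.
- Aryllithium 11 is quenched with B(OiPr)3 and worked up with dilute acid to give (3,4-diisopropoxy-2-methoxyphenyl)boronic acid F1.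
- Rhodium-catalysed asymmetric 1,4-addition of F1 to 8 under protic conditions ([Rh(OH)((S)-binap)]2, KOH (10 mol%), dioxane/H2O, 60–90 °C; Hayashi–Miyaura reaction) should give the isolable ketone (3R)-3-[2-(dimethoxymethyl)-4,5-diisopropoxy-6-methoxyphenyl]-3-(3,4-diisopropoxy-2-methoxyphenyl)-1-(4-isopropoxyphenyl)propan-1-one F2. Conversion and enantiomeric purity can be secured on F2 before the next bond is made.
- Deprotonation with LiN(SiMe3)2 (THF, −78 °C) should give the lithium (Z)-enolate of F2 F3, which is alkylated with 13 in THF/DMPU to give 15 under the same A(1,3) control.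
- Isolated 15 is then closed to 17 with dilute aqueous HCl in THF as a separate operation.

Step 3. What may go wrong: deprotonation at the other ortho position of 3, between the acetal and the isopropoxy group, which would place the formyl group on the wrong side of ring A. Fallback (sets out from 1, returns at 5): the competing site is switched off by a neighbouring phenoxide instead of by the bulk of an isopropyl group.
- Selective alkylation of the more acidic 4-OH of 1 (2-bromopropane 1.1 equiv, NaHCO3, DMF, 50 °C) gives 3-hydroxy-4-isopropoxy-5-methoxybenzaldehyde F4.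
- Acetalisation as in step 2 gives 5-(dimethoxymethyl)-2-isopropoxy-3-methoxyphenol F5.
- n-BuLi (2.2 equiv, THF, 0 °C) first forms the lithium phenoxide and then lithiates between the acetal and the methoxy group, the carbon next to the phenoxide being deactivated, to give the dilithio species lithium 5-(dimethoxymethyl)-2-isopropoxy-4-lithio-3-methoxyphenolate F6.
- DMF and a buffered aqueous quench give 2-(dimethoxymethyl)-4-hydroxy-5-isopropoxy-6-methoxybenzaldehyde F7, which is alkylated crude (2-bromopropane, K2CO3, DMF) to 5.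

Step 10. What may go wrong: enolisation toward C2 while the ketones are complexed by the Lewis acid, leading to epimerisation to the trans isomer during the slow cleavage of six ethers. Fallback (sets out from 17, returns at 18): the cleavage is driven to completion without regard to C2, and the cis relationship is restored afterwards by kinetic protonation.
- BCl3 at 0 °C → rt gives the hexaphenol as a mixture containing the C2 epimer, [(1R,2S)-1-(3,4-dihydroxy-2-methoxyphenyl)-6,7-dihydroxy-8-methoxy-1,2-dihydronaphthalene-2,3-diyl]bis[(4-hydroxyphenyl)methanone] F8.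
- Persilylation (TBSCl, imidazole, DMF) gives the hexakis(tert-butyldimethylsilyl) ether of F8 F9.
- LiN(SiMe3)2 (THF, −78 °C) converts both C2 epimers into the same lithium dienolate of F9 F10.
- Protonation at −78 °C with 2,6-di-tert-butyl-4-methylphenol should occur at C2 from the face opposite the pseudoaxial C1 aryl group and give the hexakis(tert-butyldimethylsilyl) ether of 18 F11.
- Et3N·3HF in THF then liberates 18 under non-epimerising conditions.

Further compounds

F1 | step 9 | (3,4-diisopropoxy-2-methoxyphenyl)boronic acid | COc1c(B(O)O)ccc(OC(C)C)c1OC(C)C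
F2 | step 9 | (3R)-3-[2-(dimethoxymethyl)-4,5-diisopropoxy-6-methoxyphenyl]-3-(3,4-diisopropoxy-2-methoxyphenyl)-1-(4-isopropoxyphenyl)propan-1-one | COC(OC)c1cc(OC(C)C)c(OC(C)C)c(OC)c1[C@@H](c1ccc(OC(C)C)c(OC(C)C)c1OC)CC(=O)c1ccc(OC(C)C)cc1
F3 | step 9 | lithium (Z)-enolate of F2 | COC(OC)c1cc(OC(C)C)c(OC(C)C)c(OC)c1[C@@H](c1ccc(OC(C)C)c(OC(C)C)c1OC)/C=C(\O[Li])c1ccc(OC(C)C)cc1
F4 | step 3 | 3-hydroxy-4-isopropoxy-5-methoxybenzaldehyde | COc1cc(C=O)cc(O)c1OC(C)C
F5 | step 3 | 5-(dimethoxymethyl)-2-isopropoxy-3-methoxyphenol | COc1cc(C(OC)OC)cc(O)c1OC(C)C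
F6 | step 3 | lithium 5-(dimethoxymethyl)-2-isopropoxy-4-lithio-3-methoxyphenolate | COc1c([Li])c(C(OC)OC)cc(O[Li])c1OC(C)C
F7 | step 3 | 2-(dimethoxymethyl)-4-hydroxy-5-isopropoxy-6-methoxybenzaldehyde | COc1c(C=O)c(C(OC)OC)cc(O)c1OC(C)C
F8 | step 10 | [(1R,2S)-1-(3,4-dihydroxy-2-methoxyphenyl)-6,7-dihydroxy-8-methoxy-1,2-dihydronaphthalene-2,3-diyl]bis[(4-hydroxyphenyl)methanone] (trans; C2 epimer of 18) | COc1c([C@@H]2c3c(cc(O)c(O)c3OC)C=C(C(=O)c3ccc(O)cc3)[C@H]2C(=O)c2ccc(O)cc2)ccc(O)c1O
F9 | step 10 | hexakis(tert-butyldimethylsilyl) ether of F8 | COc1c([C@@H]2c3c(cc(O[Si](C)(C)C(C)(C)C)c(O[Si](C)(C)C(C)(C)C)c3OC)C=C(C(=O)c3ccc(O[Si](C)(C)C(C)(C)C)cc3)[C@H]2C(=O)c2ccc(O[Si](C)(C)C(C)(C)C)cc2)ccc(O[Si](C)(C)C(C)(C)C)c1O[Si](C)(C)C(C)(C)C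
F10 | step 10 | lithium dienolate of F9 (C2 trigonal, C1 unchanged, enolate geometry not defined) | COc1c([C@@H]2c3c(cc(O[Si](C)(C)C(C)(C)C)c(O[Si](C)(C)C(C)(C)C)c3OC)C=C(C(=O)c3ccc(O[Si](C)(C)C(C)(C)C)cc3)C2=C(O[Li])c2ccc(O[Si](C)(C)C(C)(C)C)cc2)ccc(O[Si](C)(C)C(C)(C)C)c1O[Si](C)(C)C(C)(C)C
F11 | step 10 | hexakis(tert-butyldimethylsilyl) ether of 18 (1R,2R; cis) | COc1c([C@@H]2c3c(cc(O[Si](C)(C)C(C)(C)C)c(O[Si](C)(C)C(C)(C)C)c3OC)C=C(C(=O)c3ccc(O[Si](C)(C)C(C)(C)C)cc3)[C@@H]2C(=O)c2ccc(O[Si](C)(C)C(C)(C)C)cc2)ccc(O[Si](C)(C)C(C)(C)C)c1O[Si](C)(C)C(C)(C)C
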